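**Retrosynthetic overview**
1. Target ⇐ its 1,3-acetonide ⇐ (key step) iridium-catalysed decarboxylative ring contraction of a 15-membered cyclic allyl carbonate: CO2 leaves, the C6–C7 bond forms, the ten-membered carbocycle appears and the C6 alkoxide closes the γ-lactone.
2. Cyclic carbonate ⇐ angeloylation at O8 ⇐ Nozaki–Hiyama–Kishi macrocyclisation of a bromoacrylate/enal (C7–C8 bond).
3. Bromo-enal ⇐ C2-symmetric diol + CO2 + methyl (Z)-3-bromo-2-(bromomethyl)acrylate; the carbonate desymmetrises the chain, masks O6 and is the tether that is later extruded.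
4. Diol ⇐ boron aldol (sets C1) and 1,3-anti reduction (sets C3) of a methyl ketone and an aldehyde, both made from (Z)-3-iodobut-2-en-1-ol, so both Z-trisubstituted alkenes are fixed in the first step.
5. Rings in order: 1,3-dioxane (protection) → 15-membered carbonate ring → ten-membered carbocycle → γ-lactone.

Assumption: locants follow the germacrane skeleton (lactone O on C6, ring fusion C6/C7, ester on C8, hydroxyls on C1 and C3, alkenes C4=C5 and C9=C10, exocyclic C11=C13, C12 the lactone carbonyl); the SMILES is read as (1S,3S,4Z,6S,7S,8R,9Z) with a cis-fused lactone and an angelate, (Z)-2-methylbut-2-enoate.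

**Step 1**
Reactants: 1 but-2-yn-1-ol
Product: 3 (Z)-3-iodobut-2-en-1-ol, via cyclic vinylalanate 2 (not isolated)
Conditions: NaAlH2(OCH2CH2OMe)2, THF, 0 °C to rt; then I2, −78 to 0 °C
Reagents that add atoms: iodine, II
Why: Hydroxyl-directed trans-hydroalumination of the propargylic alcohol places aluminium on C3 in a five-membered oxa-aluminacycle and iodinolysis with retention gives only the (Z)-vinyl iodide (alkyne hydroalumination–iodination).

**Step 2**
Reactants: 3 (Z)-3-iodobut-2-en-1-ol
Product: 4 tert-butyl{[(Z)-3-iodobut-2-en-1-yl]oxy}dimethylsilane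
Conditions: TBSCl, imidazole, CH2Cl2, 0 °C to rt
Reagents that add atoms: tert-butyldimethylsilyl chloride, C[Si](C)(Cl)C(C)(C)C
Why: Routine silyl ether protection of the primary allylic alcohol so that the vinyl iodide can be metalated.

**Step 3**
Reactants: 4 tert-butyl{[(Z)-3-iodobut-2-en-1-yl]oxy}dimethylsilane; 5 N-methoxy-N-methylacetamide
Product: 7 (Z)-5-[(tert-butyldimethylsilyl)oxy]-3-methylpent-3-en-2-one, via alkenyllithium 6 (not isolated)
Conditions: t-BuLi (2.1 equiv), Et2O, −78 °C; then 5, −78 to 0 °C; then H2O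
Reagents that add atoms: none
Why: Iodine–lithium exchange gives a configurationally stable alkenyllithium that acylates the Weinreb amide through a chelated tetrahedral intermediate, so the (Z)-methyl enone forms without over-addition (Weinreb ketone synthesis).

**Step 4**
Reactants: 4 tert-butyl{[(Z)-3-iodobut-2-en-1-yl]oxy}dimethylsilane; 8 N,N-dimethylformamide
Product: 10 (Z)-4-[(tert-butyldimethylsilyl)oxy]-2-methylbut-2-enal, via alkenylmagnesium chloride 9 (not isolated)
Conditions: i-PrMgCl·LiCl (1.1 equiv), THF, −20 °C to rt; then 8, 0 °C to rt; then H2O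
Reagents that add atoms: none
Why: Iodine–magnesium exchange with the LiCl-activated isopropyl Grignard reagent gives the alkenylmagnesium chloride with retention of geometry, and DMF formylates it through a magnesium hemiaminal alkoxide that releases the (Z)-enal only on hydrolysis, so the milder magnesium reagent cannot add to the aldehyde product (Bouveault-type formylation).

**Step 5**
Reactants: 7 (Z)-5-[(tert-butyldimethylsilyl)oxy]-3-methylpent-3-en-2-one; 10 (Z)-4-[(tert-butyldimethylsilyl)oxy]-2-methylbut-2-enal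
Product: 12 (2Z,6S,7Z)-1,9-bis[(tert-butyldimethylsilyl)oxy]-6-hydroxy-3,7-dimethylnona-2,7-dien-4-one, via enol diisopinocampheylborinate 11 (not isolated)
Conditions: (+)-Ipc2BCl, Et3N, Et2O, 0 °C; then 10, −78 to −20 °C; then H2O2, MeOH, aq. NaH2PO4/Na2HPO4 (pH 7)
Reagents that add atoms: none
Why: Paterson boron aldol, in which the methyl-ketone enol borinate from (+)-Ipc2BCl adds to the si face of the (Z)-enal through a cyclic six-membered transition state and so sets the future C1 as (S) under reagent control.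

**Step 6**
Reactants: 12 (2Z,6S,7Z)-1,9-bis[(tert-butyldimethylsilyl)oxy]-6-hydroxy-3,7-dimethylnona-2,7-dien-4-one
Product: 13 (2Z,4S,6S,7Z)-1,9-bis[(tert-butyldimethylsilyl)oxy]-3,7-dimethylnona-2,7-diene-4,6-diol
Conditions: Me4NBH(OAc)3, MeCN/AcOH (1:1), −25 °C
Reagents that add atoms: none
Why: Evans–Saksena reduction, in which the C1 hydroxyl binds the triacetoxyborohydride and delivers hydride intramolecularly through a chair transition state, giving the 1,3-anti diol and so the future C3 as (S) by 1,2-reduction of the enone.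

**Step 7**
Reactants: 13 (2Z,4S,6S,7Z)-1,9-bis[(tert-butyldimethylsilyl)oxy]-3,7-dimethylnona-2,7-diene-4,6-diol
Product: 14 (4S,6S)-4,6-bis{(Z)-4-[(tert-butyldimethylsilyl)oxy]but-2-en-2-yl}-2,2-dimethyl-1,3-dioxane
Conditions: 2,2-dimethoxypropane, PPTS (cat.), CH2Cl2, rt
Reagents that add atoms: 2,2-dimethoxypropane, COC(C)(C)OC
Why: Acid-catalysed transketalisation (acetonide formation) masks the anti-1,3-diol as a dioxane that survives base, oxidants and low-valent metals, while the primary silyl ethers are untouched.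

**Step 8**
Reactants: 14 (4S,6S)-4,6-bis{(Z)-4-[(tert-butyldimethylsilyl)oxy]but-2-en-2-yl}-2,2-dimethyl-1,3-dioxane
Product: 15 (2Z,2'Z)-3,3'-[(4S,6S)-2,2-dimethyl-1,3-dioxane-4,6-diyl]bis(but-2-en-1-ol)
Conditions: TBAF, THF, 0 °C to rt
Reagents that add atoms: none
Why: Fluoride cleaves both primary silyl ethers (desilylation) to a C2-symmetric diol whose two hydroxyls are homotopic, so that mono-functionalisation can give only one compound.

**Step 9**
Reactants: 16 methyl 2-(bromomethyl)prop-2-enoate
Product: 18 methyl (Z)-3-bromo-2-(bromomethyl)prop-2-enoate, via tribromide 17 (not isolated)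
Conditions: Br2, CH2Cl2, 0 °C; then Et3N (1.0 equiv), Et2O, 0 °C to rt
Reagents that add atoms: bromine, BrBr
Why: Bromine adds across the acrylate and, because the α-carbon carries no hydrogen, E2 loss of HBr can only take a hydrogen from a CH2Br group, giving the β-bromoacrylate with the vinyl bromine anti to the ester (bromination–dehydrobromination).

**Step 10**
Reactants: 15 (2Z,2'Z)-3,3'-[(4S,6S)-2,2-dimethyl-1,3-dioxane-4,6-diyl]bis(but-2-en-1-ol); 18 methyl (Z)-3-bromo-2-(bromomethyl)prop-2-enoate
Product: 20 methyl (E)-3-bromo-2-({[({(2Z)-3-[(4S,6S)-6-[(2Z)-4-hydroxybut-2-en-2-yl]-2,2-dimethyl-1,3-dioxan-4-yl]but-2-en-1-yl}oxy)carbonyl]oxy}methyl)prop-2-enoate, via caesium alkyl carbonate 19 (not isolated)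
Conditions: 15 (3 equiv), Cs2CO3, CO2 (1 atm), Bu4NI (cat.), DMF, rt; then 18 (1 equiv), rt; excess 15 recovered
Reagents that add atoms: carbon dioxide, O=C=O
Why: Alkylative carbonation, in which the caesium alkyl carbonate formed from one hydroxyl and CO2 is O-alkylated by the allylic bromide in an SN2 step (the vinyl bromide is inert), and the C2 symmetry of the excess diol means only one mono-carbonate can form; this carbonate desymmetrises the chain, masks the future O6 and is the tether for the ring contraction.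

**Step 11**
Reactants: 20 the mono-carbonate alcohol
Product: 21 methyl (E)-3-bromo-2-({[({(2Z)-3-[(4S,6S)-2,2-dimethyl-6-[(2Z)-4-oxobut-2-en-2-yl]-1,3-dioxan-4-yl]but-2-en-1-yl}oxy)carbonyl]oxy}methyl)prop-2-enoate
Conditions: MnO2 (activated, excess), CH2Cl2, rt
Reagents that add atoms: none
Why: MnO2 oxidises the remaining primary allylic alcohol to the (Z)-enal (allylic oxidation) without touching the carbonate, the vinyl bromide or the acetonide and without E/Z isomerisation.

**Step 12**
Reactants: 21 the bromoacrylate enal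
Product: 22 15-membered cyclic carbonate alcohol (ring C6H2–O–C(=O)–O–C13H2–C11(CO2Me)=C7H–C8H(OH)–C9H=C10(Me)–C1–C2H2–C3–C4(Me)=C5H; C1 and C3 held as the (S,S)-acetonide; (8R); C7=C11 E; C4=C5 and C9=C10 Z)
Conditions: CrCl2 (4 equiv), NiCl2 (2 mol %), N-{2-[(4S)-4-isopropyl-4,5-dihydro-1,3-oxazol-2-yl]-6-methylphenyl}methanesulfonamide (4.4 equiv), Et3N, THF, rt, slow addition of 21 to 0.002 M
Reagents that add atoms: none
Why: Nozaki–Hiyama–Kishi reaction, in which zerovalent nickel inserts into the activated vinyl C–Br bond, transmetalation gives an alkenylchromium species that adds to the aldehyde with retention of alkene geometry to close the unstrained 15-membered ring, and the chromium-bound chiral sulfonamide is used to select the aldehyde face that gives (8R).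

**Step 13**
Reactants: 22 the cyclic carbonate alcohol; 23 angelic acid, (Z)-2-methylbut-2-enoic acid
Product: 25 8-O-angelate of 22, via mixed anhydride 24 (not isolated)
Conditions: 23, 2,4,6-trichlorobenzoyl chloride, Et3N, toluene, rt; then 22, 75 °C
Reagents that add atoms: none
Why: Yamaguchi esterification, in which the mixed anhydride acylates the hindered C8 alcohol with retention at C8 and the DMAP-free protocol avoids isomerisation of the angelate to the tiglate.

**Step 14**
Reactants: 25 the cyclic carbonate angelate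
Product: 27 (1S,3S,6S,7S,8R)-8-angeloyloxy-1,3-O-isopropylidene-1,3-dihydroxygermacra-4Z,9Z,11(13)-trien-6,12-olide, via hydroxy ester 26 (not isolated)
Conditions: [Ir(cod)Cl]2 (5 mol %), (R)-SEGPHOS (10 mol %), 4-cyano-3-nitrobenzoic acid (20 mol %), Cs2CO3 (20 mol %), THF, 70 °C, 0.005 M
Reagents that add atoms: none
Why: Proposed new method: the iridium catalyst ionises the allylic C13–O bond of the cyclic carbonate, the expelled alkyl carbonate loses CO2 to leave the C6 alkoxide on the metal, β-hydride elimination turns it into the (Z)-enal and the 2-(methoxycarbonyl)allyl ligand then adds through its C7 terminus in a closed chair transition state, so that the 15-membered ring contracts to the ten-membered carbocycle in a redox-neutral, base-free way, the ligand fixing the C6 face (S) and the ester-chelated allyl geometry giving the syn adduct (7S), whose alkoxide lactonises to the cis-fused α-methylene lactone; the closest known reaction type is the intermolecular iridium-catalysed transfer-hydrogenative 2-(alkoxycarbonyl)allylation of primary alcohols with acrylate-derived allylic carbonates, which has not been run on a substrate where donor and alcohol are tied together as one cyclic carbonate.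

**Step 15**
Reactants: 27 the acetonide-protected lactone
Product: 28 (1S,3S,4Z,6S,7S,8R,9Z)-8-angeloyloxy-1,3-dihydroxygermacra-4,9,11(13)-trien-6,12-olide (CNP0152559.4)
Conditions: AcOH/H2O (4:1), 40 °C
Reagents that add atoms: none
Why: Mild acetal hydrolysis removes the anti-configured acetonide, which sits in a strained twist-boat and is therefore labile, without touching the lactone, the angelate or any stereocentre.

**Compound list**
1 | but-2-yn-1-ol | CC#CCO | starting material
2 | cyclic vinylalanate, sodium 2,2-bis(2-methoxyethoxy)-3-methyl-2,5-dihydro-1,2-oxaaluminol-2-uide | CC1=CCO[Al-]1(OCCOC)OCCOC.[Na+] | intermediate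
3 | (Z)-3-iodobut-2-en-1-ol | C/C(I)=C/CO | intermediate
4 | tert-butyl{[(Z)-3-iodobut-2-en-1-yl]oxy}dimethylsilane | C/C(I)=C/CO[Si](C)(C)C(C)(C)C | intermediate
5 | N-methoxy-N-methylacetamide | CC(=O)N(C)OC | starting material
6 | alkenyllithium, {(E)-4-[(tert-butyldimethylsilyl)oxy]but-2-en-2-yl}lithium (lithium cis to the CH2OTBS group) | C/C([Li])=C/CO[Si](C)(C)C(C)(C)C | intermediate
7 | (Z)-5-[(tert-butyldimethylsilyl)oxy]-3-methylpent-3-en-2-one | CC(=O)/C(C)=C\CO[Si](C)(C)C(C)(C)C | intermediate
8 | N,N-dimethylformamide | CN(C)C=O | starting material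
9 | alkenylmagnesium chloride, {(Z)-4-[(tert-butyldimethylsilyl)oxy]but-2-en-2-yl}magnesium chloride (magnesium cis to the CH2OTBS group) | C/C([Mg]Cl)=C/CO[Si](C)(C)C(C)(C)C | intermediate
10 | (Z)-4-[(tert-butyldimethylsilyl)oxy]-2-methylbut-2-enal | O=C/C(C)=C\CO[Si](C)(C)C(C)(C)C | intermediate
11 | enol diisopinocampheylborinate of 7 | C[C@@H]1[C@@H](B(OC(=C)/C(C)=C\CO[Si](C)(C)C(C)(C)C)[C@H]3C[C@H]4C[C@@H]([C@@H]3C)C4(C)C)C[C@H]2C[C@@H]1C2(C)C | intermediate
12 | (2Z,6S,7Z)-1,9-bis[(tert-butyldimethylsilyl)oxy]-6-hydroxy-3,7-dimethylnona-2,7-dien-4-one | CC(C)(C)[Si](C)(C)OC/C=C(/C)C(=O)C[C@H](O)/C(C)=C\CO[Si](C)(C)C(C)(C)C | intermediate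
13 | (2Z,4S,6S,7Z)-1,9-bis[(tert-butyldimethylsilyl)oxy]-3,7-dimethylnona-2,7-diene-4,6-diol | CC(C)(C)[Si](C)(C)OC/C=C(/C)[C@@H](O)C[C@H](O)/C(C)=C\CO[Si](C)(C)C(C)(C)C | intermediate
14 | (4S,6S)-4,6-bis{(Z)-4-[(tert-butyldimethylsilyl)oxy]but-2-en-2-yl}-2,2-dimethyl-1,3-dioxane | CC(C)(C)[Si](C)(C)OC/C=C(/C)[C@@H]1C[C@H](OC(C)(C)O1)/C(C)=C\CO[Si](C)(C)C(C)(C)C | intermediate
15 | (2Z,2'Z)-3,3'-[(4S,6S)-2,2-dimethyl-1,3-dioxane-4,6-diyl]bis(but-2-en-1-ol) | OC/C=C(/C)[C@@H]1C[C@H](OC(C)(C)O1)/C(C)=C\CO | intermediate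
16 | methyl 2-(bromomethyl)prop-2-enoate | C=C(CBr)C(=O)OC | starting material
17 | tribromide, methyl 2,3-dibromo-2-(bromomethyl)propanoate | BrCC(Br)(CBr)C(=O)OC | intermediate
18 | methyl (Z)-3-bromo-2-(bromomethyl)prop-2-enoate (Br cis to CH2Br) | Br/C=C(\CBr)C(=O)OC | intermediate
19 | caesium alkyl carbonate of 15 (one hydroxyl carbonated) | [Cs+].[O-]C(=O)OC/C=C(/C)[C@@H]1C[C@H](OC(C)(C)O1)/C(C)=C\CO | intermediate
20 | mono-carbonate alcohol: methyl (E)-3-bromo-2-({[({(2Z)-3-[(4S,6S)-6-[(2Z)-4-hydroxybut-2-en-2-yl]-2,2-dimethyl-1,3-dioxan-4-yl]but-2-en-1-yl}oxy)carbonyl]oxy}methyl)prop-2-enoate (Br cis to CH2O) | Br/C=C(\COC(=O)OC/C=C(/C)[C@@H]1C[C@H](OC(C)(C)O1)/C(C)=C\CO)C(=O)OC | intermediate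
21 | bromoacrylate enal: as 20 with the free CH2OH oxidised to the (Z)-enal | Br/C=C(\COC(=O)OC/C=C(/C)[C@@H]1C[C@H](OC(C)(C)O1)/C(C)=C\C=O)C(=O)OC | intermediate
22 | 15-membered cyclic carbonate alcohol, (8R), C1/C3 as (S,S)-acetonide, C7=C11 E, C4=C5 and C9=C10 Z, CO2Me on C11 | O=C1OC/C=C(/C)[C@@H]2C[C@H](OC(C)(C)O2)/C(C)=C\[C@@H](O)/C=C(C(=O)OC)\CO1 | intermediate
23 | angelic acid, (Z)-2-methylbut-2-enoic acid | C/C=C(/C)C(=O)O | starting material
24 | mixed anhydride, (Z)-2-methylbut-2-enoic 2,4,6-trichlorobenzoic anhydride | C/C=C(/C)C(=O)OC(=O)c1c(Cl)cc(Cl)cc1Cl | intermediate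
25 | 8-O-angelate of 22, (8R) | O=C1OC/C=C(/C)[C@@H]2C[C@H](OC(C)(C)O2)/C(C)=C\[C@@H](OC(=O)/C(C)=C\C)/C=C(C(=O)OC)\CO1 | intermediate
26 | hydroxy ester: methyl (1S,3S,6S,7S,8R)-8-angeloyloxy-6-hydroxy-1,3-O-isopropylidene-1,3-dihydroxygermacra-4Z,9Z,11(13)-trien-12-oate | C=C(C(=O)OC)[C@H]1[C@@H](O)/C=C(/C)[C@@H]2C[C@H](OC(C)(C)O2)/C(C)=C\[C@H]1OC(=O)/C(C)=C\C | intermediate
27 | (1S,3S,6S,7S,8R)-8-angeloyloxy-1,3-O-isopropylidene-1,3-dihydroxygermacra-4Z,9Z,11(13)-trien-6,12-olide | C=C1C(=O)O[C@H]2/C=C(/C)[C@@H]3C[C@H](OC(C)(C)O3)/C(C)=C\[C@@H](OC(=O)/C(C)=C\C)[C@@H]12 | intermediate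
28 | (1S,3S,4Z,6S,7S,8R,9Z)-8-angeloyloxy-1,3-dihydroxygermacra-4,9,11(13)-trien-6,12-olide (CNP0152559.4) | C=C1C(=O)O[C@H]2/C=C(/C)[C@@H](O)C[C@H](O)/C(C)=C\[C@@H](OC(=O)/C(C)=C\C)[C@@H]12 | target

**Step count and risks**
Total step count: 15. Longest linear sequence: 13 steps (1, 2, 3, 5, 6, 7, 8, 10, 11, 12, 13, 14, 15); steps 4 and 9 are side branches.

The three steps most likely to fail are 5, 12 and 14.

Step 5 (aldol, enantiocontrol at C1): methyl-ketone boron aldols often give only moderate enantiomeric excess, and any shortfall is carried into every later diastereomer ratio. The fallback sets out from 7. TMSOTf and Et3N convert it into the trimethylsilyl enol ether of 7 F1, which is added to 10 in a catalytic Mukaiyama aldol under the B-butyl oxazaborolidinone Lewis acid made from N-tosyltryptophan and butylboronic acid, in EtCN at −78 °C. Acidic work-up removes the silyl group and the route is rejoined at 12.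

Step 12 (macrocyclisation, control at C8): ring closure to a 15-membered ring is routine for this coupling, but the level and even the sense of ligand control at C8 are not secure. The fallback sets out from 21 and drops ligand control: CrCl2 with NiCl2 (cat.) in DMSO gives both C8 epimers, which are separated. The (8R)-alcohol 22 continues through step 13. The (8S)-epimer of 22 F2 is esterified with 23 under Mitsunobu conditions (PPh3, DIAD, toluene, 0 °C), which inverts C8 and gives the same angelate 25, so both epimers converge and the route is rejoined at 25.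

Step 14 (the proposed ring contraction): the risks are reductive loss of the allyl unit (metal hydride and allyl on one centre), ionisation or 1,4-elimination involving the allylic angelate, and an unproven sense of induction in the cyclic case. The enantiomeric ligand is the first thing to test if the wrong C6/C7 pair dominates. The fallback uses known chemistry and sets out from 25. K2CO3 (cat.) in MeOH at 0 °C methanolyses the carbonate to the 6,13-diol F3. MnO2 oxidises only the electron-rich C6 allylic alcohol, giving the hydroxy enal F4. MsCl/Et3N followed by LiBr converts the C13 alcohol into the allylic bromide F5. CrCl2 in THF at 0.003 M then closes the ten-membered ring by the known intramolecular Nozaki–Hiyama allylation of 2-(alkoxycarbonyl)allyl bromides, which favours the cis-lactone; the chromium alkoxide lactonises and the route is rejoined at 27, before step 15.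

**Further compounds**
F1 | step 5 | trimethylsilyl enol ether of 7, tert-butyldimethyl{[(Z)-3-methyl-4-(trimethylsilyloxy)penta-2,4-dien-1-yl]oxy}silane | C=C(O[Si](C)(C)C)/C(C)=C\CO[Si](C)(C)C(C)(C)C
F2 | step 12 | (8S)-epimer of 22 | O=C1OC/C=C(/C)[C@@H]2C[C@H](OC(C)(C)O2)/C(C)=C\[C@H](O)/C=C(C(=O)OC)\CO1
F3 | step 14 | 6,13-diol: methyl (E)-2-(hydroxymethyl)alk-2-enoate with (8R)-angelate, free C6 CH2OH and the (S,S)-acetonide | OC/C=C(/C)[C@@H]1C[C@H](OC(C)(C)O1)/C(C)=C\[C@@H](OC(=O)/C(C)=C\C)/C=C(\CO)C(=O)OC
F4 | step 14 | hydroxy enal: as F3 with C6 oxidised to the (Z)-enal | O=C/C=C(/C)[C@@H]1C[C@H](OC(C)(C)O1)/C(C)=C\[C@@H](OC(=O)/C(C)=C\C)/C=C(\CO)C(=O)OC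
F5 | step 14 | allylic bromide: as F4 with C13 OH replaced by Br | O=C/C=C(/C)[C@@H]1C[C@H](OC(C)(C)O1)/C(C)=C\[C@@H](OC(=O)/C(C)=C\C)/C=C(\CBr)C(=O)OC
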